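**Retrosynthetic overview**
- Feature used: C1 is a tertiary carbinol bonded to the benzylic ether carbon C2, and C2–H lies δ to a C1 carbonyl along C1–C5–C4–O3–C2. Cutting C1–C2 (hydrogen returned to C2) gives an open-chain α-silyloxy ketone with a 3,4-dimethoxybenzyl ether on C4.
- Ring order: ring 1 (C1, C2, O3, C4, C5) first, by photocyclisation of the open chain; ring 2 (C1, C5, C6, O7, C8) last, by O7–C8 Williamson closure after masking the C1 hydroxyl. The trans fusion follows from the trans C8 and C6 arms on ring 1.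
- The ketone comes from a terminal alkene (C1=C8) by dihydroxylation, primary silylation and oxidation; the O3–C2 ether comes from 3,4-dimethoxybenzyl bromide.
- C5 and C6 come from an Evans syn-aldol of a crotonyl imide with 3,4-dimethoxybenzaldehyde (acyl carbon = C4, vinyl group = C1–C8).

Key step: step 9

Numbering used for all compounds: C1(OH)–C2(Ar)–O3–C4H2–C5(H)–C6(Ar)–O7–C8H2, fusion bond C1–C5; Ar = 3,4-dimethoxyphenyl; TBS = tert-butyldimethylsilyl; SEM = 2-(trimethylsilyl)ethoxymethyl.
Assumption: the target is taken exactly as drawn, i.e. with the two oxolane rings trans-fused (C1–OH and C5–H on opposite faces), configuration 1S,2R,5S,6R.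

Step 1
Reactants: 1 (R)-4-benzyl-1,3-oxazolidin-2-one; 2 (E)-but-2-enoic anhydride
Product: 3 (R)-4-benzyl-3-[(E)-but-2-enoyl]-1,3-oxazolidin-2-one
Conditions: Et3N, LiCl, THF, −20 °C → rt
Reagents that add atoms: none
Why: N-acylation of the oxazolidinone by the anhydride under LiCl/Et3N activation should give the crotonyl imide without a strong base that could add to the enoyl unit.

Step 2
Reactants: 3 (R)-4-benzyl-3-[(E)-but-2-enoyl]-1,3-oxazolidin-2-one; 4 3,4-dimethoxybenzaldehyde
Product: 7 (R)-4-benzyl-3-[(2R,3R)-3-(3,4-dimethoxyphenyl)-2-ethenyl-3-hydroxypropanoyl]-1,3-oxazolidin-2-one, via dibutylboron dienolate 5 (not isolated), via dibutylboron aldolate 6 (not isolated)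
Conditions: Bu2BOTf, Et3N, CH2Cl2, −78 → 0 °C; 4, −78 → 0 °C; then pH 7 buffer, MeOH, H2O2, 0 °C
Reagents that add atoms: none
Why: Evans syn-aldol reaction, in which the (Z)-boron dienolate reacts at its α-carbon through a closed chair (Zimmerman–Traxler) transition state on the face away from the benzyl group of the (R)-auxiliary, setting C5 and C6 (both R in this compound) with the vinyl group (future C1–C8) syn to the hydroxyl and the acyl carbon as future C4.

Step 3
Reactants: 7 (R)-4-benzyl-3-[(2R,3R)-3-(3,4-dimethoxyphenyl)-2-ethenyl-3-hydroxypropanoyl]-1,3-oxazolidin-2-one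
Product: 8 (1R,2S)-1-(3,4-dimethoxyphenyl)-2-ethenylpropane-1,3-diol
Conditions: LiBH4, MeOH (1 equiv), THF, 0 °C
Reagents that add atoms: none
Why: Reductive cleavage of the imide by LiBH4 should free the primary C4 alcohol and the recoverable auxiliary without touching the alkene or either stereocentre.

Step 4
Reactants: 8 (1R,2S)-1-(3,4-dimethoxyphenyl)-2-ethenylpropane-1,3-diol; 9 3,4-dimethoxybenzyl bromide
Product: 11 (1R,2S)-1-(3,4-dimethoxyphenyl)-2-{[(3,4-dimethoxyphenyl)methoxy]methyl}but-3-en-1-ol, via dibutylstannylene acetal 10 (not isolated)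
Conditions: Bu2SnO, toluene, reflux (−H2O); then 9, Bu4NBr, toluene, 80 °C
Reagents that add atoms: none
Why: Regioselective O-alkylation through the stannylene acetal of the 1,3-diol, whose primary oxygen is the more nucleophilic, should install the O3–C2 benzylic ether and leave the C6 hydroxyl free.

Step 5
Reactants: 11 (1R,2S)-1-(3,4-dimethoxyphenyl)-2-{[(3,4-dimethoxyphenyl)methoxy]methyl}but-3-en-1-ol
Product: 12 tert-butyl{[(1R,2S)-1-(3,4-dimethoxyphenyl)-2-{[(3,4-dimethoxyphenyl)methoxy]methyl}but-3-en-1-yl]oxy}dimethylsilane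
Conditions: TBSOTf, 2,6-lutidine, CH2Cl2, −78 → 0 °C
Reagents that add atoms: tert-butyldimethylsilyl trifluoromethanesulfonate, CC(C)(C)[Si](C)(C)OS(=O)(=O)C(F)(F)F
Why: Silylation of the hindered benzylic alcohol with the silyl triflate protects C6–O as an ether that offers no abstractable hydrogen near the later carbonyl, and doing it after the alkylation avoids base-induced silyl migration.

Step 6
Reactants: 12 tert-butyl{[(1R,2S)-1-(3,4-dimethoxyphenyl)-2-{[(3,4-dimethoxyphenyl)methoxy]methyl}but-3-en-1-yl]oxy}dimethylsilane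
Product: 13 1,2-diol at C1/C8 (C4–O-3,4-dimethoxybenzyl and C6–OTBS as in 12; both C1 epimers)
Conditions: OsO4 (2 mol %), N-methylmorpholine N-oxide, acetone/H2O, rt
Reagents that add atoms: osmium tetroxide OsO4, O=[Os](=O)(=O)=O; N-methylmorpholine N-oxide, C[N+]1([O-])CCOCC1; water, O
Why: Catalytic syn-dihydroxylation of the terminal alkene places oxygen on C1 and C8, and the C1 configuration does not matter because C1 becomes a ketone.

Step 7
Reactants: 13 1,2-diol at C1/C8
Product: 14 secondary alcohol at C1 with C8–OTBS and C6–OTBS (both C1 epimers)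
Conditions: TBSCl, imidazole, CH2Cl2, 0 °C
Reagents that add atoms: tert-butyldimethylsilyl chloride, CC(C)(C)[Si](C)(C)Cl
Why: Silylation of a primary/secondary 1,2-diol is selective for the primary hydroxyl, giving the C8 silyl ether whose γ-atom relative to the later carbonyl is silicon and carries no hydrogen.

Step 8
Reactants: 14 secondary alcohol at C1 with C8–OTBS and C6–OTBS
Product: 15 (3S,4R)-1,4-bis[(tert-butyldimethylsilyl)oxy]-4-(3,4-dimethoxyphenyl)-3-{[(3,4-dimethoxyphenyl)methoxy]methyl}butan-2-one (C5 S, C6 R in target numbering)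
Conditions: Dess–Martin periodinane, pyridine, CH2Cl2, 0 °C → rt
Reagents that add atoms: none
Why: Dess–Martin oxidation under buffered, non-basic conditions should give the α-silyloxy ketone without epimerising C5 or eliminating either β-oxygen substituent.

Step 9
Reactants: 15 (3S,4R)-1,4-bis[(tert-butyldimethylsilyl)oxy]-4-(3,4-dimethoxyphenyl)-3-{[(3,4-dimethoxyphenyl)methoxy]methyl}butan-2-one
Product: 17 (2R,3S,4S)-4-[(R)-[(tert-butyldimethylsilyl)oxy](3,4-dimethoxyphenyl)methyl]-3-{[(tert-butyldimethylsilyl)oxy]methyl}-2-(3,4-dimethoxyphenyl)oxolan-3-ol (1S,2R,5S,6R in target numbering), via 1,5-biradical 16 (not isolated)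
Conditions: hν (medium-pressure Hg lamp, Pyrex filter, λ > 300 nm), degassed benzene (0.01 M), rt
Reagents that add atoms: none
Why: The n,π*-excited C1 carbonyl abstracts the benzylic ether hydrogen on C2 through a seven-membered transition state (O=C1–C5–C4–O3–C2–H), and the resulting 1,5-biradical 16 couples at C1 and C2. This is the Norrish–Yang photocyclisation of β-alkoxy ketones to 3-hydroxytetrahydrofurans, a known reaction type applied here to an open-chain α-silyloxy ketone. Ring 1 (C1, C2, O3, C4, C5) closes by combination of the ketyl carbon with the benzylic carbon, a five-membered closure of the 1,5-biradical. C1 is controlled by the existing C5 centre, the CH2OTBS arm on the ketyl carbon turning away from the CH(OTBS)Ar arm so that the hydroxyl ends cis to it; C2 is controlled by the forming C1 centre, the aryl group taking the side opposite the CH2OTBS arm and so cis to the hydroxyl. The step needs abstraction at C2 to beat α-cleavage and any other abstraction: the ketone has no γ-hydrogen (the γ atoms are O3, the C6 oxygen, an aryl carbon and silicon), the only other δ C–H bonds are unactivated Si–CH3 bonds, and C2–H is both benzylic and α to oxygen. Light above 300 nm excites the ketone and not the dimethoxyarenes, and because ring 2 is not yet closed the C8 and C6 arms are free to end trans.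

Step 10
Reactants: 17 (2R,3S,4S)-4-[(R)-[(tert-butyldimethylsilyl)oxy](3,4-dimethoxyphenyl)methyl]-3-{[(tert-butyldimethylsilyl)oxy]methyl}-2-(3,4-dimethoxyphenyl)oxolan-3-ol
Product: 18 SEM ether of 17 at the tertiary C1 oxygen (C8–OTBS and C6–OTBS kept; 1S,2R,5S,6R in target numbering)
Conditions: SEMCl, iPr2NEt, ClCH2CH2Cl, 60 °C
Reagents that add atoms: 2-(trimethylsilyl)ethoxymethyl chloride, C[Si](C)(C)CCOCCl
Why: O-alkylation of the tertiary alcohol with the α-chloro ether masks C1–O as an acetal that cannot migrate, so that no C1 alkoxide is present in step 13 to close an oxirane onto C8 ahead of the strained ring-2 closure, and it is later removed by fluoride instead of acid.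

Step 11
Reactants: 18 SEM ether of 17
Product: 19 diol with C8H2OH and (R)-C6H(OH)Ar on ring 1 and C1–OSEM (1S,2R,5S,6R in target numbering)
Conditions: Bu4NF, THF, 0 °C → rt
Reagents that add atoms: none
Why: Fluoride-mediated desilylation cleaves both tert-butyldimethylsilyl ethers, while the SEM ether is inert to Bu4NF at room temperature.

Step 12
Reactants: 19 diol with C8H2OH, C6H(OH)Ar and C1–OSEM
Product: 20 primary C8 4-methylbenzenesulfonate of 19 (C6–OH free, C1–OSEM)
Conditions: TsCl, pyridine, DMAP (cat.), CH2Cl2, 0 °C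
Reagents that add atoms: 4-methylbenzenesulfonyl chloride, Cc1ccc(cc1)S(=O)(=O)Cl
Why: Sulfonylation is selective for the primary C8 hydroxyl over the more hindered secondary benzylic C6 hydroxyl, and the resulting neopentyl-type tosylate has no β-hydrogen and cannot eliminate.

Step 13
Reactants: 20 primary C8 4-methylbenzenesulfonate of 19
Product: 22 (1S,2R,5S,6R)-2,6-bis(3,4-dimethoxyphenyl)-1-{[2-(trimethylsilyl)ethoxy]methoxy}-3,7-dioxabicyclo[3.3.0]octane (trans-fused), via sodium alkoxide 21 (not isolated)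
Conditions: NaH, THF, 0 → 50 °C
Reagents that add atoms: none
Why: Intramolecular Williamson etherification (5-exo-tet) by the C6 alkoxide, the only alkoxide present, at C8 closes ring 2 without touching a stereocentre, the trans fusion following from the trans C8 and C6 arms set in step 9.

Step 14
Reactants: 22 (1S,2R,5S,6R)-2,6-bis(3,4-dimethoxyphenyl)-1-{[2-(trimethylsilyl)ethoxy]methoxy}-3,7-dioxabicyclo[3.3.0]octane
Product: 23 (1S,2R,5S,6R)-2,6-bis(3,4-dimethoxyphenyl)-3,7-dioxabicyclo[3.3.0]octan-1-ol (CNP0422369.8)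
Conditions: Bu4NF, DMPU, 4 Å MS, 80 °C
Reagents that add atoms: none
Why: Fluoride attack at silicon fragments the acetal ether with loss of fluorotrimethylsilane, ethene and formaldehyde and frees the tertiary alcohol under non-acidic conditions that should not ionise the strained bis-benzylic ether.

**Compound list**
1 | (R)-4-benzyl-1,3-oxazolidin-2-one | O=C1N[C@H](Cc2ccccc2)CO1 | starting material
2 | (E)-but-2-enoic anhydride | C/C=C/C(=O)OC(=O)/C=C/C | starting material
3 | (R)-4-benzyl-3-[(E)-but-2-enoyl]-1,3-oxazolidin-2-one | C/C=C/C(=O)N1[C@H](Cc2ccccc2)COC1=O | intermediate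
4 | 3,4-dimethoxybenzaldehyde | COc1ccc(C=O)cc1OC | starting material
5 | (Z)-dibutylboron dienolate of 3 | CCCCB(CCCC)O/C(=C\C=C)N1[C@H](Cc2ccccc2)COC1=O | intermediate
6 | dibutylboron aldolate of 7 | O=C(N1[C@H](Cc2ccccc2)COC1=O)[C@H](C=C)[C@@H](OB(CCCC)CCCC)c1ccc(OC)c(OC)c1 | intermediate
7 | (R)-4-benzyl-3-[(2R,3R)-3-(3,4-dimethoxyphenyl)-2-ethenyl-3-hydroxypropanoyl]-1,3-oxazolidin-2-one | O=C(N1[C@H](Cc2ccccc2)COC1=O)[C@H](C=C)[C@@H](O)c1ccc(OC)c(OC)c1 | intermediate
8 | (1R,2S)-1-(3,4-dimethoxyphenyl)-2-ethenylpropane-1,3-diol | OC[C@H](C=C)[C@@H](O)c1ccc(OC)c(OC)c1 | intermediate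
9 | 3,4-dimethoxybenzyl bromide | COc1ccc(CBr)cc1OC | starting material
10 | dibutylstannylene acetal of 8 | CCCC[Sn]1(CCCC)OC[C@H](C=C)[C@H](c2ccc(OC)c(OC)c2)O1 | intermediate
11 | (1R,2S)-1-(3,4-dimethoxyphenyl)-2-{[(3,4-dimethoxyphenyl)methoxy]methyl}but-3-en-1-ol | COc1ccc(COC[C@H](C=C)[C@@H](O)c2ccc(OC)c(OC)c2)cc1OC | intermediate
12 | TBS ether of 11 at the C6 oxygen | COc1ccc(COC[C@H](C=C)[C@@H](O[Si](C)(C)C(C)(C)C)c2ccc(OC)c(OC)c2)cc1OC | intermediate
13 | C1/C8 1,2-diol from 12 (both C1 epimers) | COc1ccc(COC[C@H](C(O)CO)[C@@H](O[Si](C)(C)C(C)(C)C)c2ccc(OC)c(OC)c2)cc1OC | intermediate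
14 | C1 secondary alcohol with C8–OTBS and C6–OTBS (both C1 epimers) | COc1ccc(COC[C@H](C(O)CO[Si](C)(C)C(C)(C)C)[C@@H](O[Si](C)(C)C(C)(C)C)c2ccc(OC)c(OC)c2)cc1OC | intermediate
15 | (3S,4R)-1,4-bis[(tert-butyldimethylsilyl)oxy]-4-(3,4-dimethoxyphenyl)-3-{[(3,4-dimethoxyphenyl)methoxy]methyl}butan-2-one | COc1ccc(COC[C@H](C(=O)CO[Si](C)(C)C(C)(C)C)[C@@H](O[Si](C)(C)C(C)(C)C)c2ccc(OC)c(OC)c2)cc1OC | intermediate
16 | 1,5-biradical (ketyl at C1, benzylic radical at C2) | COc1ccc([CH]OC[C@H]([C](O)CO[Si](C)(C)C(C)(C)C)[C@@H](O[Si](C)(C)C(C)(C)C)c2ccc(OC)c(OC)c2)cc1OC | intermediate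
17 | (2R,3S,4S)-4-[(R)-[(tert-butyldimethylsilyl)oxy](3,4-dimethoxyphenyl)methyl]-3-{[(tert-butyldimethylsilyl)oxy]methyl}-2-(3,4-dimethoxyphenyl)oxolan-3-ol | COc1ccc(cc1OC)[C@H]2OC[C@@H]([C@@H](O[Si](C)(C)C(C)(C)C)c3ccc(OC)c(OC)c3)[C@]2(O)CO[Si](C)(C)C(C)(C)C | intermediate
18 | SEM ether of 17 at the C1 oxygen | COc1ccc(cc1OC)[C@H]2OC[C@@H]([C@@H](O[Si](C)(C)C(C)(C)C)c3ccc(OC)c(OC)c3)[C@]2(OCOCC[Si](C)(C)C)CO[Si](C)(C)C(C)(C)C | intermediate
19 | diol: C8H2OH and (R)-C6H(OH)Ar on ring 1, C1–OSEM | COc1ccc(cc1OC)[C@H]2OC[C@@H]([C@@H](O)c3ccc(OC)c(OC)c3)[C@]2(OCOCC[Si](C)(C)C)CO | intermediate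
20 | C8 4-methylbenzenesulfonate of 19 | COc1ccc(cc1OC)[C@H]2OC[C@@H]([C@@H](O)c3ccc(OC)c(OC)c3)[C@]2(OCOCC[Si](C)(C)C)COS(=O)(=O)c4ccc(C)cc4 | intermediate
21 | sodium C6 alkoxide of 20 | COc1ccc(cc1OC)[C@H]2OC[C@@H]([C@@H]([O-])c3ccc(OC)c(OC)c3)[C@]2(OCOCC[Si](C)(C)C)COS(=O)(=O)c4ccc(C)cc4.[Na+] | intermediate
22 | (1S,2R,5S,6R)-2,6-bis(3,4-dimethoxyphenyl)-1-{[2-(trimethylsilyl)ethoxy]methoxy}-3,7-dioxabicyclo[3.3.0]octane | COc1ccc([C@H]2OC[C@H]3[C@H](c4ccc(OC)c(OC)c4)OC[C@]23OCOCC[Si](C)(C)C)cc1OC | intermediate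
23 | (1S,2R,5S,6R)-2,6-bis(3,4-dimethoxyphenyl)-3,7-dioxabicyclo[3.3.0]octan-1-ol | COc1ccc([C@H]2OC[C@H]3[C@H](c4ccc(OC)c(OC)c4)OC[C@]23O)cc1OC | target

Total step count: 14. Longest linear sequence: 14 steps (1 and 2 to 23).

**Steps most likely to fail**

Step 9 (key step). What may go wrong: the 1,5-biradical may collapse with too little facial preference at C1 and C2, or revert to ketone and fragment by α-cleavage, so that 17 arrives as a minor part of an epimer mixture. Fallback: the C1 configuration is set by a polar addition instead of by radical coupling. It sets out from 17 taken as the C1/C2 epimer mixture and comes back at 17 as one isomer. HF·pyridine/pyridine in THF at 0 °C removes only the primary silyl group and should give the 1,2-diol F1. NaIO4 in THF/pH 7 buffer cleaves the C1–C8 bond to the ring ketone F2, in which C1 is no longer a stereocentre; C2 (benzylic, α to the carbonyl) can be equilibrated through the enol with Et3N, the 2,4-cis isomer being separated and the trans isomer recycled. (iPrO)Me2SiCH2MgCl with CeCl3 in THF at −78 °C should add to the carbonyl from the face opposite the aryl group and the C6 arm and give the β-hydroxysilane F3. Tamao oxidation of the C–Si bond (KF, KHCO3, H2O2, THF/MeOH) gives the diol F4, and TBSCl/imidazole silylates its primary hydroxyl and returns 17.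

Step 13. What may go wrong: in the trans arrangement the C6 alkoxide reaches the back of the neopentyl C8–O bond only with strain, so sulfonyl transfer to the C6 oxygen or slow decomposition may outrun ring closure. Fallback: the roles of the two carbons are exchanged. It sets out from diol 19 and comes back at 22, and forms no compound outside the list (F0). Camphorsulfonic acid (cat.) with 4 Å molecular sieves in CH2Cl2 ionises the electron-rich benzylic C6 alcohol and the primary C8 hydroxyl captures the cation, the cationic cyclodehydration used for furofuran lignans. A planar cation needs no backside trajectory, and the aryl group should settle on the side of ring 2 away from C4, which is the C6 configuration of the target.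

Step 10. What may go wrong: the tertiary hydroxyl, flanked on its own face by the C2 aryl group and the C6 arm, may resist alkylation, and forcing conditions may cost a silyl ether. Fallback: no protecting group on C1–O and ring closure without an alkoxide. It sets out from 17 and comes back at 23. Bu4NF in THF should give the triol F5. TsCl, Et3N and Bu2SnO (cat.) in CH2Cl2 tosylate only the primary hydroxyl of the 1,2-diol through its stannylene and give the hydroxy tosylate F6. Heating F6 with 2,6-lutidine in MeCN lets the neutral C6 hydroxyl displace the tosylate by five-membered participation, while the tertiary hydroxyl, not being deprotonated, should not close the oxirane; this gives 23 directly.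

**Further compounds**
F1 | step 9 | 1,2-diol from 17 after loss of the primary silyl group (C1/C2 epimer mixture, C6–OTBS kept) | COc1ccc(cc1OC)C2OC[C@@H]([C@@H](O[Si](C)(C)C(C)(C)C)c3ccc(OC)c(OC)c3)C2(O)CO
F2 | step 9 | (2R,4S)-4-[(R)-[(tert-butyldimethylsilyl)oxy](3,4-dimethoxyphenyl)methyl]-2-(3,4-dimethoxyphenyl)oxolan-3-one | COc1ccc(cc1OC)[C@H]2OC[C@@H]([C@@H](O[Si](C)(C)C(C)(C)C)c3ccc(OC)c(OC)c3)C2=O
F3 | step 9 | β-hydroxysilane: ring 1 with C1–OH and C8H2–SiMe2(OiPr), C6–OTBS | COc1ccc(cc1OC)[C@H]2OC[C@@H]([C@@H](O[Si](C)(C)C(C)(C)C)c3ccc(OC)c(OC)c3)[C@]2(O)C[Si](C)(C)OC(C)C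
F4 | step 9 | diol: ring 1 with C1–OH and C8H2OH, C6–OTBS (single isomer, configured as 17) | COc1ccc(cc1OC)[C@H]2OC[C@@H]([C@@H](O[Si](C)(C)C(C)(C)C)c3ccc(OC)c(OC)c3)[C@]2(O)CO
F5 | step 10 | triol: ring 1 with C1–OH, C8H2OH and (R)-C6H(OH)Ar | COc1ccc(cc1OC)[C@H]2OC[C@@H]([C@@H](O)c3ccc(OC)c(OC)c3)[C@]2(O)CO
F6 | step 10 | C8 4-methylbenzenesulfonate of the triol (C1–OH and C6–OH free) | COc1ccc(cc1OC)[C@H]2OC[C@@H]([C@@H](O)c3ccc(OC)c(OC)c3)[C@]2(O)COS(=O)(=O)c4ccc(C)cc4
F0 | step 13 | none | none
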